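**Strategy.** The ring CH that carries the CH2O arm (C1, flanked by the C2(Me)=C3 alkene and the gem-dimethyl carbon C6) is allylic, and the arm carbon bears an aryl ether oxygen. The C1–CH2 bond is therefore made by an Ireland–Claisen rearrangement. The precursor is the (coumarin-7-yloxy)acetate of a cyclohex-2-enol (ester oxygen on C3, alkene C1=C2, acetate already on C5). Its α-carbon passes suprafacially to C1, relaying the C3 carbinol configuration to C1 and moving the alkene to C2=C3. The carboxyl tether is then excised by Barton decarboxylation. The enol comes from 2,4,4-trimethylcyclohexenone by dehydrogenation, enantioselective β-borylation and CBS reduction.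

Key step: step 6

Remark: 1 and 7 are taken as catalogue compounds; the sense of induction of the ligand in step 2 is to be confirmed on the first run and the ligand enantiomer chosen to give the 5R product.

Step 1
Reactants: 1 2,4,4-trimethylcyclohex-2-en-1-one
Product: 2 2,4,4-trimethylcyclohexa-2,5-dien-1-one
Conditions: DDQ (1.3 equiv), 1,4-dioxane, reflux
Reagents that add atoms: none
Why: DDQ dehydrogenation of a 4,4-disubstituted cyclohexenone can only introduce the C5=C6 alkene (C4 is quaternary), and the cross-conjugated dienone cannot aromatise.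

Step 2
Reactants: 2 2,4,4-trimethylcyclohexa-2,5-dien-1-one
Product: 4 (R)-5-hydroxy-2,4,4-trimethylcyclohex-2-en-1-one, via β-boryl ketone 3 (not isolated)
Conditions: CuCl (5 mol %), NaOt-Bu (10 mol %), Josiphos ligand (6 mol %, enantiomer per the remark), B2pin2 (1.1 equiv), MeOH (2 equiv), THF, 0 °C to rt; then NaBO3·4H2O, THF/H2O, rt
Reagents that add atoms: bis(pinacolato)diboron, CC1(C)OB(OC1(C)C)B1OC(C)(C)C(C)(C)O1 (boron carried in 3 only); sodium perborate, [Na+].[Na+].O[B-]1(O)OO[B-](O)(O)OO1 (oxygen of the new hydroxyl)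
Why: Copper-catalysed enantioselective conjugate borylation of a cyclic enone should attack C5 of the α-unsubstituted enone in preference to the α-methylated one, the chiral bisphosphine choosing the face and so setting C5 as R, which the stereoretentive perborate oxidation of the C–B bond keeps.

Step 3
Reactants: 4 (R)-5-hydroxy-2,4,4-trimethylcyclohex-2-en-1-one
Product: 5 (R)-2,2,4-trimethyl-5-oxocyclohex-3-en-1-yl acetate
Conditions: Ac2O, pyridine, DMAP (cat.), CH2Cl2, 0 °C
Reagents that add atoms: acetic anhydride, CC(=O)OC(C)=O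
Why: DMAP-catalysed acetylation of the secondary alcohol at 0 °C is mild enough to avoid E1cB loss of acetate from the β-acyloxy ketone and touches no stereocentre.

Step 4
Reactants: 5 (R)-2,2,4-trimethyl-5-oxocyclohex-3-en-1-yl acetate
Product: 6 (1R,5R)-5-hydroxy-2,2,4-trimethylcyclohex-3-en-1-yl acetate
Conditions: (S)-2-methyl-CBS-oxazaborolidine (20 mol %), catecholborane (1.5 equiv), toluene, −78 °C
Reagents that add atoms: none
Why: In this Corey–Bakshi–Shibata reduction the 2-methylalkenyl side of the enone acts as the large group, so the (S)-catalyst should deliver hydride to give the R carbinol, trans to the acetoxy group, by catalyst control, while catecholborane at −78 °C leaves acetate and alkene alone.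

Step 5
Reactants: 6 (1R,5R)-5-hydroxy-2,2,4-trimethylcyclohex-3-en-1-yl acetate; 7 [(2-oxo-2H-chromen-7-yl)oxy]acetic acid
Product: 8 (1R,5R)-5-acetoxy-2,4,4-trimethylcyclohex-2-en-1-yl [(2-oxo-2H-chromen-7-yl)oxy]acetate
Conditions: EDC·HCl (1.5 equiv), DMAP (0.2 equiv), CH2Cl2, 0 °C to rt
Reagents that add atoms: none
Why: Steglich-type carbodiimide esterification acylates the allylic alcohol with retention, so the trans relationship set in step 4 is carried into the rearrangement precursor.

Step 6
Reactants: 8 (1R,5R)-5-acetoxy-2,4,4-trimethylcyclohex-2-en-1-yl [(2-oxo-2H-chromen-7-yl)oxy]acetate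
Product: 11 2-[(1R,5R)-5-acetoxy-2,6,6-trimethylcyclohex-2-en-1-yl]-2-[(2-oxo-2H-chromen-7-yl)oxy]acetic acid (both epimers at the acid α-carbon), via silyl ketene acetal 9 (not isolated), via trimethylsilyl ester 10 (not isolated)
Conditions: LiHMDS (1.3 equiv) added to 8 and TMSCl/Et3N (3 equiv, premixed) in THF, −78 °C; warm to rt, then 50 °C; 1 M HCl work-up
Reagents that add atoms: chlorotrimethylsilane, C[Si](C)(C)Cl (silicon carried in 9 and 10 only, lost on work-up)
Why: LiHMDS removes a proton from the α-aryloxy CH2 (several pKa units more acidic than the acetate CH3, and lithium-chelated), the enolate is silylated at once to the (Z)-ketene acetal 9, and on warming a concerted suprafacial [3,3] shift through a six-membered transition state gives silyl ester 10, hydrolysed on work-up. The closest known reaction type is the Ireland–Claisen rearrangement of allyl glycolates and aryloxyacetates of cyclohex-2-enols. No ring is closed. The new ring stereocentre is controlled by the carbinol centre of 8: the C–C bond must form on the ring face that carries the departing C–O bond, which turns R at the carbinol carbon into R at the ring CH, trans to the acetoxy group, while the alkene moves to its position in the target; the second new centre, the exocyclic α-carbon, depends on ketene acetal geometry and chair/boat preference and is removed in step 7. The step needs chemoselective enolisation beside the acetate and the coumarin lactone, secured by the α-aryloxy acidification, the non-nucleophilic base and the internal TMSCl quench, and it needs bond formation next to the gem-dimethyl carbon, which an intramolecular thermal shift should tolerate.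

Step 7
Reactants: 11 2-[(1R,5R)-5-acetoxy-2,6,6-trimethylcyclohex-2-en-1-yl]-2-[(2-oxo-2H-chromen-7-yl)oxy]acetic acid
Product: 13 (1R,5R)-4,6,6-trimethyl-5-{[(2-oxo-2H-chromen-7-yl)oxy]methyl}cyclohex-3-en-1-yl acetate (target), via Barton ester 12 (not isolated)
Conditions: 1-hydroxypyridine-2(1H)-thione, DCC, DMAP (cat.), CH2Cl2, 0 °C to rt, dark; then t-BuSH (10 equiv), visible light (tungsten lamp), rt
Reagents that add atoms: 1-hydroxypyridine-2(1H)-thione, On1ccccc1=S (carried in 12 only)
Why: In this Barton reductive decarboxylation, visible-light homolysis of the thiohydroxamate N–O bond and loss of CO2 give an α-aryloxyalkyl radical that takes hydrogen from t-BuSH; both α-epimers converge, no ring stereocentre is involved, and the coumarin does not absorb at this wavelength.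

**Compound list**

1 | 2,4,4-trimethylcyclohex-2-en-1-one | CC1=CC(C)(C)CCC1=O | starting material
2 | 2,4,4-trimethylcyclohexa-2,5-dien-1-one | CC1=CC(C)(C)C=CC1=O | intermediate
3 | (R)-2,4,4-trimethyl-5-(4,4,5,5-tetramethyl-1,3,2-dioxaborolan-2-yl)cyclohex-2-en-1-one | CC1(C)OB(OC1(C)C)[C@@H]1CC(=O)C(C)=CC1(C)C | intermediate
4 | (R)-5-hydroxy-2,4,4-trimethylcyclohex-2-en-1-one | O[C@@H]1CC(=O)C(C)=CC1(C)C | intermediate
5 | (R)-2,2,4-trimethyl-5-oxocyclohex-3-en-1-yl acetate | CC(=O)O[C@@H]1CC(=O)C(C)=CC1(C)C | intermediate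
6 | (1R,5R)-5-hydroxy-2,2,4-trimethylcyclohex-3-en-1-yl acetate | CC(=O)O[C@@H]1C[C@@H](O)C(C)=CC1(C)C | intermediate
7 | [(2-oxo-2H-chromen-7-yl)oxy]acetic acid | OC(=O)COc1ccc2ccc(=O)oc2c1 | starting material
8 | (1R,5R)-5-acetoxy-2,4,4-trimethylcyclohex-2-en-1-yl [(2-oxo-2H-chromen-7-yl)oxy]acetate | CC(=O)O[C@@H]1C[C@@H](OC(=O)COc2ccc3ccc(=O)oc3c2)C(C)=CC1(C)C | intermediate
9 | (1R,5R)-2,2,4-trimethyl-5-({(Z)-2-[(2-oxo-2H-chromen-7-yl)oxy]-1-[(trimethylsilyl)oxy]ethenyl}oxy)cyclohex-3-en-1-yl acetate | CC(=O)O[C@@H]1C[C@@H](O/C(O[Si](C)(C)C)=C/Oc2ccc3ccc(=O)oc3c2)C(C)=CC1(C)C | intermediate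
10 | trimethylsilyl 2-[(1R,5R)-5-acetoxy-2,6,6-trimethylcyclohex-2-en-1-yl]-2-[(2-oxo-2H-chromen-7-yl)oxy]acetate (both α-epimers) | CC(=O)O[C@@H]1CC=C(C)[C@@H](C(Oc2ccc3ccc(=O)oc3c2)C(=O)O[Si](C)(C)C)C1(C)C | intermediate
11 | 2-[(1R,5R)-5-acetoxy-2,6,6-trimethylcyclohex-2-en-1-yl]-2-[(2-oxo-2H-chromen-7-yl)oxy]acetic acid (both α-epimers) | CC(=O)O[C@@H]1CC=C(C)[C@@H](C(Oc2ccc3ccc(=O)oc3c2)C(=O)O)C1(C)C | intermediate
12 | 2-thioxopyridin-1(2H)-yl 2-[(1R,5R)-5-acetoxy-2,6,6-trimethylcyclohex-2-en-1-yl]-2-[(2-oxo-2H-chromen-7-yl)oxy]acetate (both α-epimers) | CC(=O)O[C@@H]1CC=C(C)[C@@H](C(Oc2ccc3ccc(=O)oc3c2)C(=O)On2ccccc2=S)C1(C)C | intermediate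
13 | (1R,5R)-4,6,6-trimethyl-5-{[(2-oxo-2H-chromen-7-yl)oxy]methyl}cyclohex-3-en-1-yl acetate | CC(=O)O[C@@H]1CC=C(C)[C@@H](COc2ccc3ccc(=O)oc3c2)C1(C)C | target

**Count.** Total steps: 7. Longest linear sequence: 7 steps (1 to 13); 7 enters at step 5.

**Steps most likely to fail**

Step 6. The amide base or the ester enolate may attack the coumarin lactone or its enone, or the hindered ketene acetal may fragment to a ketene before the shift onto the ring carbon next to the gem-dimethyl group. The fallback forms the same bond by an anionic [2,3] shift with no coumarin or ester present and attaches the coumarin afterwards. It sets out from 4. Silylation (TBSCl, imidazole, DMF) should give (R)-5-[(tert-butyldimethylsilyl)oxy]-2,4,4-trimethylcyclohex-2-en-1-one F1. Reduction as in step 4 should give (1R,5R)-5-[(tert-butyldimethylsilyl)oxy]-2,4,4-trimethylcyclohex-2-en-1-ol F2. O-Alkylation (KH, Bu3SnCH2I, THF) should give tributyl({[(1R,5R)-5-[(tert-butyldimethylsilyl)oxy]-2,4,4-trimethylcyclohex-2-en-1-yl]oxy}methyl)stannane F3. Tin–lithium exchange (n-BuLi, THF, −78 °C) then triggers the suprafacial Wittig–Still rearrangement to [(1R,5R)-5-[(tert-butyldimethylsilyl)oxy]-2,6,6-trimethylcyclohex-2-en-1-yl]methanol F4. Mitsunobu etherification with umbelliferone (PPh3, DIAD, THF) should give 7-{[(1R,5R)-5-[(tert-butyldimethylsilyl)oxy]-2,6,6-trimethylcyclohex-2-en-1-yl]methoxy}-2H-chromen-2-one F5. Desilylation (TBAF, THF) should give 7-{[(1R,5R)-5-hydroxy-2,6,6-trimethylcyclohex-2-en-1-yl]methoxy}-2H-chromen-2-one F6. Acetylation (Ac2O, pyridine, DMAP) comes back to the route at 13.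

Step 2. The catalyst may discriminate poorly between the two enone β-positions or between the two faces at the β-carbon next to the quaternary centre, and the new hydroxyl may be lost by retro-oxa-Michael elimination during oxidation. The fallback sets the same C–O bond by asymmetric epoxidation and reductive opening. It sets out from 2. Nucleophilic epoxidation of the less substituted enone under chiral primary-amine iminium catalysis (9-amino-9-deoxy-epi-cinchona alkaloid salt, aqueous H2O2, dioxane) should give (1S,6S)-3,5,5-trimethyl-7-oxabicyclo[4.1.0]hept-3-en-2-one F7. Reductive cleavage of the Cα–O bond of the epoxy ketone with sodium phenylselenide ((PhSe)2, NaBH4, AcOH, EtOH, 0 °C) keeps the β C–O bond and comes back to the route at 4.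

Step 4. Catalyst control may be overridden by the substrate's preference for axial hydride delivery (mismatched double stereodifferentiation), which would erode the trans selectivity. The fallback replaces catalyst control by hydroxyl-directed reduction. It sets out from 4, before acetylation. Directed triacetoxyborohydride reduction (Me4NBH(OAc)3, MeCN/AcOH, −20 °C), with intramolecular hydride delivery from the face of the C5 alkoxyborate, should give (1R,5R)-2,4,4-trimethylcyclohex-2-ene-1,5-diol F8. Carbodiimide esterification with 7 at 0 °C on the more accessible allylic hydroxyl (the other is flanked by the quaternary carbon) should give (1R,5R)-5-hydroxy-2,4,4-trimethylcyclohex-2-en-1-yl [(2-oxo-2H-chromen-7-yl)oxy]acetate F9. Acetylation (Ac2O, pyridine, DMAP) comes back to the route at 8.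

**Further compounds**

F1 | step 6 | (R)-5-[(tert-butyldimethylsilyl)oxy]-2,4,4-trimethylcyclohex-2-en-1-one | CC(C)(C)[Si](C)(C)O[C@@H]1CC(=O)C(C)=CC1(C)C
F2 | step 6 | (1R,5R)-5-[(tert-butyldimethylsilyl)oxy]-2,4,4-trimethylcyclohex-2-en-1-ol | CC(C)(C)[Si](C)(C)O[C@@H]1C[C@@H](O)C(C)=CC1(C)C
F3 | step 6 | tributyl({[(1R,5R)-5-[(tert-butyldimethylsilyl)oxy]-2,4,4-trimethylcyclohex-2-en-1-yl]oxy}methyl)stannane | CC(C)(C)[Si](C)(C)O[C@@H]1C[C@@H](OC[Sn](CCCC)(CCCC)CCCC)C(C)=CC1(C)C
F4 | step 6 | [(1R,5R)-5-[(tert-butyldimethylsilyl)oxy]-2,6,6-trimethylcyclohex-2-en-1-yl]methanol | CC(C)(C)[Si](C)(C)O[C@@H]1CC=C(C)[C@@H](CO)C1(C)C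
F5 | step 6 | 7-{[(1R,5R)-5-[(tert-butyldimethylsilyl)oxy]-2,6,6-trimethylcyclohex-2-en-1-yl]methoxy}-2H-chromen-2-one | CC(C)(C)[Si](C)(C)O[C@@H]1CC=C(C)[C@@H](COc2ccc3ccc(=O)oc3c2)C1(C)C
F6 | step 6 | 7-{[(1R,5R)-5-hydroxy-2,6,6-trimethylcyclohex-2-en-1-yl]methoxy}-2H-chromen-2-one | O[C@@H]1CC=C(C)[C@@H](COc2ccc3ccc(=O)oc3c2)C1(C)C
F7 | step 2 | (1S,6S)-3,5,5-trimethyl-7-oxabicyclo[4.1.0]hept-3-en-2-one | CC1=CC(C)(C)[C@@H]2O[C@@H]2C1=O
F8 | step 4 | (1R,5R)-2,4,4-trimethylcyclohex-2-ene-1,5-diol | O[C@@H]1C[C@@H](O)C(C)=CC1(C)C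
F9 | step 4 | (1R,5R)-5-hydroxy-2,4,4-trimethylcyclohex-2-en-1-yl [(2-oxo-2H-chromen-7-yl)oxy]acetate | O[C@@H]1C[C@@H](OC(=O)COc2ccc3ccc(=O)oc3c2)C(C)=CC1(C)C
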